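The heptamer is cut at the ether between rings C and D into an A–B–C phenol and a D–E–F–G bromide; all seventeen hydroxyls travel as methyl ethers. Everything rests on ring E, whose C1 and C6 carry neighbouring ether oxygens (to rings D and F) with the C5 oxygen next to C6: a C1≡C6 aryne, polarised by that C5 methoxy group, takes up the ring D phenolate at C1 and magnesium at C6, which is turned into the C6 hydroxyl in the same flask. The aryne precursor is 2-iodo-3,5-dimethoxyphenyl 4-chlorobenzenesulfonate; its partner, 4-bromo-2,6-dimethoxyphenol, brings the bromide used later to join ring D to ring C.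

Key step: step 3

Remark: rings are lettered A to G from the 2,4,6-trioxygenated end ring (A) to the 3,4,5-trioxygenated end ring (G); ring E is numbered with C1 on the oxygen toward ring D and C6 on the oxygen toward ring F; the target has no stereocentre; compounds 5, 12, 18, 19 and 23 are taken as purchasable.

Step 1
Reactants: 1 3,5-dimethoxyphenol
Product: 2 2-iodo-3,5-dimethoxyphenol
Conditions: I2 (1.0 equiv), NaHCO3, THF–H2O, 0 °C
Reagents that add atoms: iodine, II
Why: Electrophilic aromatic iodination of the phenolate should favour the two equivalent positions ortho to the hydroxyl (each also para to a methoxy group) over C4, which is shielded by two flanking methoxy groups, and one equivalent of iodine at 0 °C limits di-iodination (any C4 isomer is removed by chromatography).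

Step 2
Reactants: 2 2-iodo-3,5-dimethoxyphenol; 3 4-chlorobenzenesulfonyl chloride
Product: 4 2-iodo-3,5-dimethoxyphenyl 4-chlorobenzenesulfonate
Conditions: Et3N, DMAP (cat.), CH2Cl2, 0 °C → rt
Reagents that add atoms: none
Why: O-Sulfonylation of a phenol by an arenesulfonyl chloride under amine base with DMAP catalysis is routine and leaves the aryl iodide untouched.

Step 3
Reactants: 4 2-iodo-3,5-dimethoxyphenyl 4-chlorobenzenesulfonate; 5 4-bromo-2,6-dimethoxyphenol
Product: 11 2-(4-bromo-2,6-dimethoxyphenoxy)-4,6-dimethoxyphenol, via ring D chloromagnesium phenolate 6 (not isolated), via magnesiated sulfonate 7 (not isolated), via 3,5-dimethoxybenzyne 8 (not isolated), via ring E arylmagnesium chloride 9 (not isolated), via dimethyl arylboronate 10 (not isolated)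
Conditions: 5 (2.0 equiv), i-PrMgCl·LiCl (1.95 equiv), THF, 0 °C; separately 4, i-PrMgCl·LiCl (1.05 equiv), THF, −78 °C; combine, −78 °C → rt; B(OMe)3, −78 → 0 °C; 30% aq H2O2, 0 °C → rt
Reagents that add atoms: hydrogen peroxide, OO
Why: Proposed new method: iodine–magnesium exchange at the iodine lying between two oxygen substituents gives 7, which on warming expels the ortho 4-chlorobenzenesulfonate to release aryne 8 (ring E C1≡C6); aryloxide 6, whose ortho and para carbons are blocked so that only oxygen can attack, should add at C1 and leave magnesium at C6 (9), and borylation to 10 followed by peroxide-induced aryl migration from boron to oxygen gives the C6 hydroxyl of 11. The closest known reaction type is the addition of magnesium thiolates, selenolates and amides to arynes generated from 2-iodoaryl sulfonates with electrophilic quench of the arylmagnesium formed, together with the familiar O-arylation of alkali phenoxides by arynes; a magnesium aryloxide as the nucleophile in this three-component mode is the unproven part. No ring is closed and no stereocentre is created. The selectivity needed is regiochemical, and the C5 methoxy group next to C6 should provide it: its inductive pull and the distortion it imposes on the triple bond favour negative charge at C6, so the nucleophile enters at the remote and less hindered C1. Chemoselectivity rests on the ring D bromide being inert to the Grignard reagent at these temperatures, on leaving no free i-PrMgCl·LiCl to add to the aryne, and on chelation of magnesium in 9 by the C5 methoxy and the new ether oxygen, which should hold the carbanion until the borate arrives.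

Step 4
Reactants: 5 4-bromo-2,6-dimethoxyphenol; 12 (3,4,5-trimethoxyphenyl)boronic acid
Product: 13 5-bromo-1,3-dimethoxy-2-(3,4,5-trimethoxyphenoxy)benzene
Conditions: Cu(OAc)2 (1 equiv), pyridine, 4 Å MS, CH2Cl2, air as terminal oxidant, rt (12 in excess)
Reagents that add atoms: none
Why: Chan–Lam coupling: the electron-rich boronic acid without ortho substituents transmetalates to copper and C–O reductive elimination arylates the phenol despite its two ortho methoxy groups, while the oxidative room-temperature conditions leave the aryl bromide alone.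

Step 5
Reactants: 13 5-bromo-1,3-dimethoxy-2-(3,4,5-trimethoxyphenoxy)benzene
Product: 16 [3,5-dimethoxy-4-(3,4,5-trimethoxyphenoxy)phenyl]boronic acid, via aryllithium 14 (not isolated), via lithium triisopropoxyborate 15 (not isolated)
Conditions: n-BuLi, THF, −78 °C; B(Oi-Pr)3, −78 °C → rt; 1 M aq HCl
Reagents that add atoms: triisopropyl borate, CC(C)OB(OC(C)C)OC(C)C; water, O
Why: Lithiation–borylation: bromine–lithium exchange at −78 °C outruns ortho-lithiation of the methoxy arenes, the aryllithium is captured by the borate ester, and acid hydrolysis frees the boronic acid.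

Step 6
Reactants: 11 2-(4-bromo-2,6-dimethoxyphenoxy)-4,6-dimethoxyphenol; 16 [3,5-dimethoxy-4-(3,4,5-trimethoxyphenoxy)phenyl]boronic acid
Product: 17 5-bromo-2-{2-[3,5-dimethoxy-4-(3,4,5-trimethoxyphenoxy)phenoxy]-3,5-dimethoxyphenoxy}-1,3-dimethoxybenzene (D–E–F–G bromide)
Conditions: Cu(OAc)2 (1 equiv), pyridine, 4 Å MS, CH2Cl2, air as terminal oxidant, rt (16 in excess)
Reagents that add atoms: none
Why: Chan–Lam coupling is chosen because it arylates the hindered ring E hydroxyl (between a methoxy and an aryloxy group) with a boronic acid that has no ortho substituent and, unlike a coupling with an aryl halide, cannot engage the ring D bromide of 11.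

Step 7
Reactants: 18 2,4,6-trimethoxyphenol; 19 4-bromo-2,6-dimethoxybenzaldehyde
Product: 20 2,6-dimethoxy-4-(2,4,6-trimethoxyphenoxy)benzaldehyde
Conditions: CuI (10 mol %), picolinic acid (20 mol %), K3PO4, DMSO, 90 °C, Ar
Reagents that add atoms: none
Why: Ullmann ether synthesis with the picolinic acid–copper catalyst accepts phenols with two ortho substituents, and the bromide of 19 is unhindered and activated by the para formyl group.

Step 8
Reactants: 20 2,6-dimethoxy-4-(2,4,6-trimethoxyphenoxy)benzaldehyde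
Product: 22 2,6-dimethoxy-4-(2,4,6-trimethoxyphenoxy)phenol (A–B phenol), via aryl formate 21 (not isolated)
Conditions: mCPBA, CH2Cl2, 0 °C → rt; Et3N (cat.), MeOH, rt
Reagents that add atoms: 3-chloroperoxybenzoic acid (mCPBA), OOC(=O)c1cccc(Cl)c1
Why: Baeyer–Villiger (Dakin-type) oxidation: in the Criegee adduct the electron-rich 2,6-dimethoxyaryl group migrates in preference to hydride, and the resulting aryl formate is cleaved by mild methanolysis.

Step 9
Reactants: 23 5-bromo-1,2,3-trimethoxybenzene
Product: 25 6-bromo-2,3,4-trimethoxybenzaldehyde, via α-chloro ether 24 (not isolated)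
Conditions: Cl2CHOMe, TiCl4, CH2Cl2, 0 °C; H2O
Reagents that add atoms: dichloromethyl methyl ether, COC(Cl)Cl; water, O
Why: Rieche formylation: the two free positions of 23 are equivalent, each para to one methoxy group and ortho to another, so electrophilic substitution can only give the aldehyde with formyl and bromine on neighbouring carbons.

Step 10
Reactants: 22 2,6-dimethoxy-4-(2,4,6-trimethoxyphenoxy)phenol; 25 6-bromo-2,3,4-trimethoxybenzaldehyde
Product: 26 6-[2,6-dimethoxy-4-(2,4,6-trimethoxyphenoxy)phenoxy]-2,3,4-trimethoxybenzaldehyde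
Conditions: CuI (10 mol %), picolinic acid (20 mol %), K3PO4, DMSO, 90 °C, Ar
Reagents that add atoms: none
Why: Ullmann ether synthesis: the bromide of 25 is activated by the ortho formyl group and has a hydrogen on its other side, and the picolinic acid–copper system accepts the 2,6-dimethoxyphenol 22.

Step 11
Reactants: 26 6-[2,6-dimethoxy-4-(2,4,6-trimethoxyphenoxy)phenoxy]-2,3,4-trimethoxybenzaldehyde
Product: 28 6-[2,6-dimethoxy-4-(2,4,6-trimethoxyphenoxy)phenoxy]-2,3,4-trimethoxyphenol (A–B–C phenol), via aryl formate 27 (not isolated)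
Conditions: mCPBA, CH2Cl2, 0 °C → rt; Et3N (cat.), MeOH, rt
Reagents that add atoms: 3-chloroperoxybenzoic acid (mCPBA), OOC(=O)c1cccc(Cl)c1
Why: Baeyer–Villiger (Dakin-type) oxidation as in step 8: the aryl group, carrying ortho and para oxygen donors, migrates to oxygen and the formate is removed by methanolysis, placing the hydroxyl at ring C C6 between the ring B ether and a methoxy group.

Step 12
Reactants: 17 D–E–F–G bromide; 28 A–B–C phenol
Product: 29 2-{4-[2-(4-{2-[3,5-dimethoxy-4-(3,4,5-trimethoxyphenoxy)phenoxy]-3,5-dimethoxyphenoxy}-3,5-dimethoxyphenoxy)-3,4,5-trimethoxyphenoxy]-3,5-dimethoxyphenoxy}-1,3,5-trimethoxybenzene (heptadecamethyl ether of the target)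
Conditions: CuI (20 mol %), picolinic acid (40 mol %), K3PO4, DMSO, 100 °C, Ar
Reagents that add atoms: none
Why: Ullmann ether synthesis pairing a hindered phenol with a bromide that has no ortho substituent, the same pairing as in steps 7 and 10, with no other halide or free hydroxyl in either partner.

Step 13
Reactants: 29 heptadecamethyl ether of the target
Product: 31 2-{4-[2-(4-{2-[3,5-dihydroxy-4-(3,4,5-trihydroxyphenoxy)phenoxy]-3,5-dihydroxyphenoxy}-3,5-dihydroxyphenoxy)-3,4,5-trihydroxyphenoxy]-3,5-dihydroxyphenoxy}benzene-1,3,5-triol (target), via aryloxyborane 30 (not isolated)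
Conditions: BBr3 (excess), CH2Cl2, −78 °C → rt; MeOH then H2O, 0 °C; work-up under Ar
Reagents that add atoms: none
Why: Lewis-acid ether cleavage: BBr3 binds each methoxy oxygen and bromide removes the methyl group by SN2 attack, whereas the diaryl ether bonds offer no sp3 carbon and should survive, and hydrolysis of the aryloxyboranes frees all seventeen hydroxyls.

Compound list
1 | 3,5-dimethoxyphenol | COc1cc(O)cc(OC)c1 | starting material
2 | 2-iodo-3,5-dimethoxyphenol | COc1cc(O)c(I)c(OC)c1 | intermediate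
3 | 4-chlorobenzenesulfonyl chloride | O=S(=O)(Cl)c1ccc(Cl)cc1 | starting material
4 | 2-iodo-3,5-dimethoxyphenyl 4-chlorobenzenesulfonate | COc1cc(OC)c(I)c(OS(=O)(=O)c2ccc(Cl)cc2)c1 | intermediate
5 | 4-bromo-2,6-dimethoxyphenol | COc1cc(Br)cc(OC)c1O | starting material
6 | chloromagnesium 4-bromo-2,6-dimethoxyphenolate | COc1cc(Br)cc(OC)c1O[Mg]Cl | intermediate (not isolated)
7 | 2-(chloromagnesio)-3,5-dimethoxyphenyl 4-chlorobenzenesulfonate | COc1cc(OC)c([Mg]Cl)c(OS(=O)(=O)c2ccc(Cl)cc2)c1 | intermediate (not isolated)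
8 | 3,5-dimethoxybenzyne (1,2-didehydro-3,5-dimethoxybenzene) | COC1=CC(OC)=CC#C1 | intermediate (not isolated)
9 | [2-(4-bromo-2,6-dimethoxyphenoxy)-4,6-dimethoxyphenyl]magnesium chloride | COc1cc(OC)c([Mg]Cl)c(Oc2c(OC)cc(Br)cc2OC)c1 | intermediate (not isolated)
10 | dimethyl [2-(4-bromo-2,6-dimethoxyphenoxy)-4,6-dimethoxyphenyl]boronate | COc1cc(OC)c(B(OC)OC)c(Oc2c(OC)cc(Br)cc2OC)c1 | intermediate (not isolated)
11 | 2-(4-bromo-2,6-dimethoxyphenoxy)-4,6-dimethoxyphenol | COc1cc(OC)c(O)c(Oc2c(OC)cc(Br)cc2OC)c1 | intermediate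
12 | (3,4,5-trimethoxyphenyl)boronic acid | COc1cc(B(O)O)cc(OC)c1OC | starting material
13 | 5-bromo-1,3-dimethoxy-2-(3,4,5-trimethoxyphenoxy)benzene | COc1cc(Br)cc(OC)c1Oc1cc(OC)c(OC)c(OC)c1 | intermediate
14 | [3,5-dimethoxy-4-(3,4,5-trimethoxyphenoxy)phenyl]lithium | COc1cc([Li])cc(OC)c1Oc1cc(OC)c(OC)c(OC)c1 | intermediate (not isolated)
15 | lithium [3,5-dimethoxy-4-(3,4,5-trimethoxyphenoxy)phenyl]tri(propan-2-yloxy)borate | COc1cc([B-](OC(C)C)(OC(C)C)OC(C)C)cc(OC)c1Oc1cc(OC)c(OC)c(OC)c1.[Li+] | intermediate (not isolated)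
16 | [3,5-dimethoxy-4-(3,4,5-trimethoxyphenoxy)phenyl]boronic acid | COc1cc(B(O)O)cc(OC)c1Oc1cc(OC)c(OC)c(OC)c1 | intermediate
17 | 5-bromo-2-{2-[3,5-dimethoxy-4-(3,4,5-trimethoxyphenoxy)phenoxy]-3,5-dimethoxyphenoxy}-1,3-dimethoxybenzene | COc1cc(Br)cc(OC)c1Oc1cc(OC)cc(OC)c1Oc1cc(OC)c(Oc2cc(OC)c(OC)c(OC)c2)c(OC)c1 | intermediate
18 | 2,4,6-trimethoxyphenol | COc1cc(OC)c(O)c(OC)c1 | starting material
19 | 4-bromo-2,6-dimethoxybenzaldehyde | COc1cc(Br)cc(OC)c1C=O | starting material
20 | 2,6-dimethoxy-4-(2,4,6-trimethoxyphenoxy)benzaldehyde | COc1cc(OC)c(Oc2cc(OC)c(C=O)c(OC)c2)c(OC)c1 | intermediate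
21 | 2,6-dimethoxy-4-(2,4,6-trimethoxyphenoxy)phenyl formate | COc1cc(OC)c(Oc2cc(OC)c(OC=O)c(OC)c2)c(OC)c1 | intermediate (not isolated)
22 | 2,6-dimethoxy-4-(2,4,6-trimethoxyphenoxy)phenol | COc1cc(OC)c(Oc2cc(OC)c(O)c(OC)c2)c(OC)c1 | intermediate
23 | 5-bromo-1,2,3-trimethoxybenzene | COc1cc(Br)cc(OC)c1OC | starting material
24 | 1-bromo-2-[chloro(methoxy)methyl]-3,4,5-trimethoxybenzene (racemic, as its TiCl4 complex) | COC(Cl)c1c(Br)cc(OC)c(OC)c1OC | intermediate (not isolated)
25 | 6-bromo-2,3,4-trimethoxybenzaldehyde | COc1cc(Br)c(C=O)c(OC)c1OC | intermediate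
26 | 6-[2,6-dimethoxy-4-(2,4,6-trimethoxyphenoxy)phenoxy]-2,3,4-trimethoxybenzaldehyde | COc1cc(OC)c(Oc2cc(OC)c(Oc3cc(OC)c(OC)c(OC)c3C=O)c(OC)c2)c(OC)c1 | intermediate
27 | 6-[2,6-dimethoxy-4-(2,4,6-trimethoxyphenoxy)phenoxy]-2,3,4-trimethoxyphenyl formate | COc1cc(OC)c(Oc2cc(OC)c(Oc3cc(OC)c(OC)c(OC)c3OC=O)c(OC)c2)c(OC)c1 | intermediate (not isolated)
28 | 6-[2,6-dimethoxy-4-(2,4,6-trimethoxyphenoxy)phenoxy]-2,3,4-trimethoxyphenol | COc1cc(OC)c(Oc2cc(OC)c(Oc3cc(OC)c(OC)c(OC)c3O)c(OC)c2)c(OC)c1 | intermediate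
29 | heptadecamethyl ether of the target (name as in step 12) | COc1cc(OC)c(Oc2cc(OC)c(Oc3cc(OC)c(OC)c(OC)c3Oc3cc(OC)c(Oc4cc(OC)cc(OC)c4Oc4cc(OC)c(Oc5cc(OC)c(OC)c(OC)c5)c(OC)c4)c(OC)c3)c(OC)c2)c(OC)c1 | intermediate
30 | heptadecakis(dibromoboryl) ether of 31 (idealised aryloxyborane: every hydroxyl oxygen of 31 carries BBr2) | BrB(Br)Oc1cc(OB(Br)Br)c(Oc2cc(OB(Br)Br)c(Oc3cc(OB(Br)Br)c(OB(Br)Br)c(OB(Br)Br)c3Oc3cc(OB(Br)Br)c(Oc4cc(OB(Br)Br)cc(OB(Br)Br)c4Oc4cc(OB(Br)Br)c(Oc5cc(OB(Br)Br)c(OB(Br)Br)c(OB(Br)Br)c5)c(OB(Br)Br)c4)c(OB(Br)Br)c3)c(OB(Br)Br)c2)c(OB(Br)Br)c1 | intermediate (not isolated)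
31 | CNP0351377.0 (name as in step 13) | Oc1cc(O)c(Oc2cc(O)c(Oc3cc(O)c(O)c(O)c3Oc3cc(O)c(Oc4cc(O)cc(O)c4Oc4cc(O)c(Oc5cc(O)c(O)c(O)c5)c(O)c4)c(O)c3)c(O)c2)c(O)c1 | target

Total step count: 13.
Longest linear sequence: 6 steps (steps 1, 2, 3, 6, 12, 13; the sequence 7, 8, 10, 11, 12, 13 is equally long).

Steps most likely to fail

Step 3. The hard magnesium aryloxide may add to the aryne too slowly, so that the aryne is lost to oligomerisation or the phenolate is consumed by sulfonyl transfer from 7, and the arylmagnesium may be protonated before it is borylated. The fallback uses known chemistry, sets out from 5 and needs no aryne. Nucleophilic aromatic substitution of 5 on purchased 2-fluoro-4,6-dimethoxybenzaldehyde (COc1cc(F)c(C=O)c(OC)c1; Cs2CO3, DMF, 100 °C) should give 2-(4-bromo-2,6-dimethoxyphenoxy)-4,6-dimethoxybenzaldehyde F1; the fluoride is ortho to the formyl group and the metal-free conditions spare the bromide. Baeyer–Villiger oxidation with mCPBA then gives 2-(4-bromo-2,6-dimethoxyphenoxy)-4,6-dimethoxyphenyl formate F2, and methanolysis (Et3N cat., MeOH) returns to the route at 11.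

Step 12. C–O bond formation between two large, electron-rich partners may be slow, with competing hydrodebromination of 17 and oxidative decay of the phenolate of 28 at 100 °C. The fallback sets out from 17 and reverses the roles of the partners. Bromine–lithium exchange (n-BuLi, THF, −78 °C) gives the tetramer aryllithium F3, which is captured by B(Oi-Pr)3 as the tetramer lithium triisopropoxyborate F4 and hydrolysed (1 M aq HCl) to the tetramer boronic acid F5. Chan–Lam coupling of F5 with 28 (Cu(OAc)2, pyridine, 4 Å MS, CH2Cl2, air, rt), the reaction type of step 6, returns to the route at 29.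

Step 13. Cleavage of seventeen methyl ethers may stop short, and the free polyphenol may be lost to air oxidation during isolation. The fallback sets out from 29 and replaces direct isolation by derivatisation, purification and release. After the BBr3 treatment and methanol quench the crude polyphenol is peracetylated without purification (Ac2O, pyridine, DMAP cat.) to the heptadecaacetate F6, which is stable, can be chromatographed on silica and can be separated from partly methylated material. Acid-catalysed methanolysis under argon (HCl in MeOH, rt) returns to the route at 31.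

Further compounds
F1 | step 3 | 2-(4-bromo-2,6-dimethoxyphenoxy)-4,6-dimethoxybenzaldehyde | COc1cc(OC)c(C=O)c(Oc2c(OC)cc(Br)cc2OC)c1
F2 | step 3 | 2-(4-bromo-2,6-dimethoxyphenoxy)-4,6-dimethoxyphenyl formate | COc1cc(OC)c(OC=O)c(Oc2c(OC)cc(Br)cc2OC)c1
F3 | step 12 | (4-{2-[3,5-dimethoxy-4-(3,4,5-trimethoxyphenoxy)phenoxy]-3,5-dimethoxyphenoxy}-3,5-dimethoxyphenyl)lithium | COc1cc([Li])cc(OC)c1Oc1cc(OC)cc(OC)c1Oc1cc(OC)c(Oc2cc(OC)c(OC)c(OC)c2)c(OC)c1
F4 | step 12 | lithium (4-{2-[3,5-dimethoxy-4-(3,4,5-trimethoxyphenoxy)phenoxy]-3,5-dimethoxyphenoxy}-3,5-dimethoxyphenyl)tri(propan-2-yloxy)borate | COc1cc([B-](OC(C)C)(OC(C)C)OC(C)C)cc(OC)c1Oc1cc(OC)cc(OC)c1Oc1cc(OC)c(Oc2cc(OC)c(OC)c(OC)c2)c(OC)c1.[Li+]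
F5 | step 12 | (4-{2-[3,5-dimethoxy-4-(3,4,5-trimethoxyphenoxy)phenoxy]-3,5-dimethoxyphenoxy}-3,5-dimethoxyphenyl)boronic acid | COc1cc(B(O)O)cc(OC)c1Oc1cc(OC)cc(OC)c1Oc1cc(OC)c(Oc2cc(OC)c(OC)c(OC)c2)c(OC)c1
F6 | step 13 | heptadecaacetate of 31 (every hydroxyl of 31 as its acetate) | CC(=O)Oc1cc(OC(C)=O)c(Oc2cc(OC(C)=O)c(Oc3cc(OC(C)=O)c(OC(C)=O)c(OC(C)=O)c3Oc3cc(OC(C)=O)c(Oc4cc(OC(C)=O)cc(OC(C)=O)c4Oc4cc(OC(C)=O)c(Oc5cc(OC(C)=O)c(OC(C)=O)c(OC(C)=O)c5)c(OC(C)=O)c4)c(OC(C)=O)c3)c(OC(C)=O)c2)c(OC(C)=O)c1
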